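**Plan**

- The target is 3,5,2',4'-tetrahydroxy-7,8,5'-trimethoxyflavone, with no stereocentre. The retrosynthesis removes the C3 hydroxyl, masks the 2'- and 4'-hydroxyls as isopropyl ethers and the 5-hydroxyl as a methyl ether, then cuts C4–C4a of ring C, then the vinyl C2–O1 bond, then the C1'–alkyne bond.
- Enabling feature: in 2,3,5-trimethoxyphenol the oxygen that becomes O1 has only one unsubstituted ortho carbon, the future C4a. That carbon is ortho to the future C5 methoxy group and para to the future C7 methoxy group, so an acyl cation tethered to O1 can close ring C only there.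
- Forward: rings A and B are bought as benzenes and adjusted separately (ring A phenol in 4 steps, ring B arylpropiolate in 5 steps). The chain is joined by Sonogashira coupling and phenoxide addition to the ynoate, and ring C closes last by intramolecular Friedel–Crafts acylation.
- Finish: C3 is hydroxylated by lithiation, borylation and oxidation, and one BCl3 treatment frees the 2'-, 4'- and 5-hydroxyls.
- Stereochemistry: none has to be set; the enol ether geometry of the precursor disappears when ring C becomes the pyranone.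

Key step: step 12

Remark: the phenoxide addition may give the enol ether as an E/Z mixture; the ester, acid and acid chloride are drawn as the Z isomer needed for closure, and any E isomer is carried along because both should converge in the ring closure.

**Route**

Step 1
Reactants: 1 2-hydroxy-4,6-dimethoxybenzaldehyde
Product: 2 2-(benzyloxy)-4,6-dimethoxybenzaldehyde
Conditions: BnBr, K2CO3, DMF, 60 °C
Reagents that add atoms: benzyl bromide, BrCc1ccccc1
Why: Williamson ether synthesis on the chelated phenol; the benzyl group marks the oxygen that will become O1 and keeps it distinct from the oxygen introduced in step 2.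

Step 2
Reactants: 2 2-(benzyloxy)-4,6-dimethoxybenzaldehyde
Product: 4 2-(benzyloxy)-4,6-dimethoxyphenol, via aryl formate 3 (not isolated)
Conditions: mCPBA, CH2Cl2, 0 °C → rt; aq. NaHCO3 wash; then K2CO3 (cat.), MeOH, rt
Reagents that add atoms: 3-chloroperoxybenzoic acid, O=C(OO)c1cccc(Cl)c1
Why: Baeyer–Villiger oxidation in which the electron-rich trialkoxyaryl group migrates in preference to hydrogen, followed by methanolysis of the aryl formate.

Step 3
Reactants: 4 2-(benzyloxy)-4,6-dimethoxyphenol
Product: 5 1-(benzyloxy)-2,3,5-trimethoxybenzene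
Conditions: MeI, K2CO3, acetone, reflux
Reagents that add atoms: iodomethane, CI
Why: Williamson methylation of the only free hydroxyl, which fixes the future C8 methoxy group.

Step 4
Reactants: 5 1-(benzyloxy)-2,3,5-trimethoxybenzene
Product: 6 2,3,5-trimethoxyphenol
Conditions: H2 (1 atm), 10% Pd/C, EtOAc–MeOH, rt
Reagents that add atoms: none
Why: Hydrogenolysis of the benzyl ether leaves the methyl ethers untouched and frees the phenol whose single open ortho position becomes C4a.

Step 5
Reactants: 7 2,4-dihydroxybenzaldehyde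
Product: 8 2,4-di(propan-2-yloxy)benzaldehyde
Conditions: 2-bromopropane, K2CO3, DMF, 70 °C
Reagents that add atoms: 2-bromopropane, CC(C)Br
Why: Double Williamson alkylation; isopropyl ethers are chosen because they should survive base, organolithium and mild Lewis acid yet be cleaved by BCl3 beside methyl ethers.

Step 6
Reactants: 8 2,4-di(propan-2-yloxy)benzaldehyde
Product: 10 2,4-di(propan-2-yloxy)phenol, via aryl formate 9 (not isolated)
Conditions: mCPBA, CH2Cl2, 0 °C → rt; aq. NaHCO3 wash; then K2CO3 (cat.), MeOH, rt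
Reagents that add atoms: 3-chloroperoxybenzoic acid, O=C(OO)c1cccc(Cl)c1
Why: Baeyer–Villiger oxidation of an ortho,para-dialkoxybenzaldehyde (aryl migration) and formate methanolysis turn the formyl carbon into the oxygen of the future 5'-methoxy group.

Step 7
Reactants: 10 2,4-di(propan-2-yloxy)phenol
Product: 11 1-methoxy-2,4-di(propan-2-yloxy)benzene
Conditions: MeI, K2CO3, acetone, reflux
Reagents that add atoms: iodomethane, CI
Why: Williamson methylation installs the one ring B oxygen substituent that stays as a methyl ether in the target.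

Step 8
Reactants: 11 1-methoxy-2,4-di(propan-2-yloxy)benzene
Product: 12 1-iodo-5-methoxy-2,4-di(propan-2-yloxy)benzene
Conditions: NIS, TFA (cat.), MeCN, 0 °C → rt
Reagents that add atoms: N-iodosuccinimide, O=C1CCC(=O)N1I
Why: Electrophilic aromatic iodination at the carbon para to one isopropoxy group and ortho to the other, the usual site for 1,2,4-trialkoxybenzenes; the carbon between the two isopropoxy groups is shielded.

Step 9
Reactants: 12 1-iodo-5-methoxy-2,4-di(propan-2-yloxy)benzene; 13 ethyl propiolate
Product: 14 ethyl 3-[5-methoxy-2,4-di(propan-2-yloxy)phenyl]prop-2-ynoate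
Conditions: PdCl2(PPh3)2 (cat.), CuI (cat.), K2CO3, THF, 65 °C, slow addition of 13 (excess)
Reagents that add atoms: none
Why: Sonogashira coupling (oxidative addition of the aryl iodide to zerovalent palladium, transfer of the copper acetylide, reductive elimination), run with carbonate instead of an amine so that no nucleophilic base adds to the propiolate.

Step 10
Reactants: 6 2,3,5-trimethoxyphenol; 14 ethyl 3-[5-methoxy-2,4-di(propan-2-yloxy)phenyl]prop-2-ynoate
Product: 15 ethyl (2Z)-3-[5-methoxy-2,4-di(propan-2-yloxy)phenyl]-3-(2,3,5-trimethoxyphenoxy)prop-2-enoate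
Conditions: Cs2CO3 (0.3 equiv), dry DMF, 80 °C
Reagents that add atoms: none
Why: Base-catalysed oxa-Michael addition of the phenoxide to the β-carbon of the ynoate, with anti protonation of the vinyl anion placing the aryloxy group cis to the ester (Z).

Step 11
Reactants: 15 ethyl (2Z)-3-[5-methoxy-2,4-di(propan-2-yloxy)phenyl]-3-(2,3,5-trimethoxyphenoxy)prop-2-enoate
Product: 16 (2Z)-3-[5-methoxy-2,4-di(propan-2-yloxy)phenyl]-3-(2,3,5-trimethoxyphenoxy)prop-2-enoic acid
Conditions: LiOH, THF–H2O, 40 °C; then 1 M HCl to pH 3, 0 °C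
Reagents that add atoms: lithium hydroxide, [Li+].[OH-]
Why: Saponification of the ethyl ester; cold, brief acidification should spare the enol ether.

Step 12
Reactants: 16 (2Z)-3-[5-methoxy-2,4-di(propan-2-yloxy)phenyl]-3-(2,3,5-trimethoxyphenoxy)prop-2-enoic acid
Product: 18 5,7,8-trimethoxy-2-[5-methoxy-2,4-di(propan-2-yloxy)phenyl]-4H-chromen-4-one, via acid chloride 17 (not isolated)
Conditions: (COCl)2, DMF (cat.), CH2Cl2, 0 °C → rt; evaporate; then SnCl4 (1.2 equiv), CH2Cl2 (high dilution), −78 → 0 °C
Reagents that add atoms: none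
Why: Oxalyl chloride converts the acid into acid chloride 17, and SnCl4 ionises it to an acylium ion, stabilised by the enol ether oxygen as an oxocarbenium–ketene; this ion attacks the one unsubstituted carbon ortho to the aryloxy oxygen of ring A, and proton loss restores ring A and leaves the 4-pyranone. The closest known reaction type is the Friedel–Crafts cyclisation of 3-aryloxycinnamic acids, obtained from phenols and arylpropiolates, to flavones. Ring C closes in a six-membered mode, 6-exo-trig at the activated acyl carbon (6-exo-dig for the free acylium ion), forming C4–C4a. No stereocentre is formed, and the enol ether geometry is not critical, because rotation in the oxocarbenium–ketene form should let E and Z material converge. The step needs chemoselectivity for ring A: the attacked carbon is ortho to the ring oxygen and the C5 methoxy group and para to the C7 methoxy group, whereas the reachable ring B carbon C6' (indenone closure) has one ortho methoxy group only. Capture of the acylium ion by the 2'-isopropoxy oxygen (coumarin formation with loss of the isopropyl group) is held back by the low temperature, and intermolecular acylation by dilution.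

Step 13
Reactants: 18 5,7,8-trimethoxy-2-[5-methoxy-2,4-di(propan-2-yloxy)phenyl]-4H-chromen-4-one
Product: 21 3-hydroxy-5,7,8-trimethoxy-2-[5-methoxy-2,4-di(propan-2-yloxy)phenyl]-4H-chromen-4-one, via 3-lithioflavone 19 (not isolated), via dimethyl flavon-3-ylboronate 20 (not isolated)
Conditions: LiN(iPr)2 (LDA), THF, −78 °C; B(OMe)3, −78 → 0 °C; then AcOH, 30% aq. H2O2, 0 °C → rt
Reagents that add atoms: hydrogen peroxide, OO
Why: Known flavone-to-flavonol sequence in which the amide base removes the C3 proton next to the carbonyl, the 3-lithio species is trapped as the boronate, and peroxide-induced migration from boron to oxygen gives the 3-hydroxyl.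

Step 14
Reactants: 21 3-hydroxy-5,7,8-trimethoxy-2-[5-methoxy-2,4-di(propan-2-yloxy)phenyl]-4H-chromen-4-one
Product: 22 2-(2,4-dihydroxy-5-methoxyphenyl)-3,5-dihydroxy-7,8-dimethoxy-4H-chromen-4-one
Conditions: BCl3 (excess), CH2Cl2, −78 °C → rt; then MeOH, aq. HCl
Reagents that add atoms: none
Why: Lewis acid ether cleavage in which BCl3 removes the secondary isopropyl groups and, through a six-membered chelate with the C4 carbonyl, only the peri 5-methyl ether, while the 7-, 8- and 5'-methyl ethers should be retained.

**Compound list**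

1 | 2-hydroxy-4,6-dimethoxybenzaldehyde | COc1cc(O)c(C=O)c(OC)c1 | starting material
2 | 2-(benzyloxy)-4,6-dimethoxybenzaldehyde | COc1cc(OCc2ccccc2)c(C=O)c(OC)c1 | intermediate
3 | 2-(benzyloxy)-4,6-dimethoxyphenyl formate | COc1cc(OCc2ccccc2)c(OC=O)c(OC)c1 | intermediate
4 | 2-(benzyloxy)-4,6-dimethoxyphenol | COc1cc(OCc2ccccc2)c(O)c(OC)c1 | intermediate
5 | 1-(benzyloxy)-2,3,5-trimethoxybenzene | COc1cc(OCc2ccccc2)c(OC)c(OC)c1 | intermediate
6 | 2,3,5-trimethoxyphenol | COc1cc(O)c(OC)c(OC)c1 | intermediate
7 | 2,4-dihydroxybenzaldehyde | O=Cc1ccc(O)cc1O | starting material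
8 | 2,4-di(propan-2-yloxy)benzaldehyde | CC(C)Oc1ccc(C=O)c(OC(C)C)c1 | intermediate
9 | 2,4-di(propan-2-yloxy)phenyl formate | CC(C)Oc1ccc(OC=O)c(OC(C)C)c1 | intermediate
10 | 2,4-di(propan-2-yloxy)phenol | CC(C)Oc1ccc(O)c(OC(C)C)c1 | intermediate
11 | 1-methoxy-2,4-di(propan-2-yloxy)benzene | COc1ccc(OC(C)C)cc1OC(C)C | intermediate
12 | 1-iodo-5-methoxy-2,4-di(propan-2-yloxy)benzene | COc1cc(I)c(OC(C)C)cc1OC(C)C | intermediate
13 | ethyl propiolate | C#CC(=O)OCC | starting material
14 | ethyl 3-[5-methoxy-2,4-di(propan-2-yloxy)phenyl]prop-2-ynoate | CCOC(=O)C#Cc1cc(OC)c(OC(C)C)cc1OC(C)C | intermediate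
15 | ethyl (2Z)-3-[5-methoxy-2,4-di(propan-2-yloxy)phenyl]-3-(2,3,5-trimethoxyphenoxy)prop-2-enoate | CCOC(=O)/C=C(\Oc1cc(OC)cc(OC)c1OC)c1cc(OC)c(OC(C)C)cc1OC(C)C | intermediate
16 | (2Z)-3-[5-methoxy-2,4-di(propan-2-yloxy)phenyl]-3-(2,3,5-trimethoxyphenoxy)prop-2-enoic acid | OC(=O)/C=C(\Oc1cc(OC)cc(OC)c1OC)c1cc(OC)c(OC(C)C)cc1OC(C)C | intermediate
17 | (2Z)-3-[5-methoxy-2,4-di(propan-2-yloxy)phenyl]-3-(2,3,5-trimethoxyphenoxy)prop-2-enoyl chloride | O=C(Cl)/C=C(\Oc1cc(OC)cc(OC)c1OC)c1cc(OC)c(OC(C)C)cc1OC(C)C | intermediate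
18 | 5,7,8-trimethoxy-2-[5-methoxy-2,4-di(propan-2-yloxy)phenyl]-4H-chromen-4-one | COc1cc(OC)c2c(=O)cc(-c3cc(OC)c(OC(C)C)cc3OC(C)C)oc2c1OC | intermediate
19 | 3-lithio-5,7,8-trimethoxy-2-[5-methoxy-2,4-di(propan-2-yloxy)phenyl]-4H-chromen-4-one | [Li]c1c(-c2cc(OC)c(OC(C)C)cc2OC(C)C)oc2c(OC)c(OC)cc(OC)c2c1=O | intermediate
20 | dimethyl {5,7,8-trimethoxy-2-[5-methoxy-2,4-di(propan-2-yloxy)phenyl]-4-oxo-4H-chromen-3-yl}boronate | COB(OC)c1c(-c2cc(OC)c(OC(C)C)cc2OC(C)C)oc2c(OC)c(OC)cc(OC)c2c1=O | intermediate
21 | 3-hydroxy-5,7,8-trimethoxy-2-[5-methoxy-2,4-di(propan-2-yloxy)phenyl]-4H-chromen-4-one | COc1cc(OC)c2c(=O)c(O)c(-c3cc(OC)c(OC(C)C)cc3OC(C)C)oc2c1OC | intermediate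
22 | 2-(2,4-dihydroxy-5-methoxyphenyl)-3,5-dihydroxy-7,8-dimethoxy-4H-chromen-4-one | COc1cc(-c2oc3c(OC)c(OC)cc(O)c3c(=O)c2O)c(O)cc1O | target

**Step count and risks**

Total step count: 14. Longest linear sequence: 10 steps (steps 5–14, from 2,4-dihydroxybenzaldehyde); the ring A branch (steps 1–4) joins at step 10.

Steps most likely to fail:

Step 10. The conjugate addition may stall, because the alkoxy groups ortho and para to the alkyne push electron density into the β-carbon of the ynoate. Forcing it invites ester cleavage and base-induced breakdown of the propiolate. The fallback sets out from 12, uses phenol 6, and returns to the route at 16, so steps 9–11 are bypassed. Sonogashira coupling of 12 with prop-2-yn-1-ol (PdCl2(PPh3)2, CuI, Et3N, 50 °C) should give 3-[5-methoxy-2,4-di(propan-2-yloxy)phenyl]prop-2-yn-1-ol F1. Oxidation with MnO2 in CH2Cl2 should give 3-[5-methoxy-2,4-di(propan-2-yloxy)phenyl]prop-2-ynal F2, a much stronger acceptor than the ester. Phenol 6 with catalytic Et3N in MeCN at room temperature should add to give (2Z)-3-[5-methoxy-2,4-di(propan-2-yloxy)phenyl]-3-(2,3,5-trimethoxyphenoxy)prop-2-enal F3. Pinnick oxidation (NaClO2, NaH2PO4, 2-methylbut-2-ene, t-BuOH–H2O) should then deliver acid 16.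

Step 12. The acylium ion may be intercepted by the 2'-isopropoxy oxygen of ring B, with loss of the isopropyl group and lactonisation. The Lewis acid may also cleave the enol ether, or acylation may occur between molecules at the other activated ring A carbon. The fallback sets out from 6 and 11 and returns at 18; it closes ring C through the O1–C2 bond instead. Acetylation of 6 with Ac2O and BF3·OEt2 (ortho-selective through the boron chelate, Fries type) should give 1-(2-hydroxy-3,4,6-trimethoxyphenyl)ethan-1-one F4. Vilsmeier–Haack formylation of 11 (POCl3, DMF) should give 5-methoxy-2,4-di(propan-2-yloxy)benzaldehyde F5. Claisen–Schmidt condensation of the two (KOH, EtOH) should give (2E)-1-(2-hydroxy-3,4,6-trimethoxyphenyl)-3-[5-methoxy-2,4-di(propan-2-yloxy)phenyl]prop-2-en-1-one F6. Oxidative cyclisation with catalytic I2 in DMSO at 120 °C should then give flavone 18.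

Step 13. Deprotonation at C3 may be incomplete, the amide may add to C2, the 3-lithio species may open by β-elimination of the ring phenoxide on warming, and the peroxide may over-oxidise the electron-rich rings. The fallback sets out from 18 and returns at 21; it uses electrophilic instead of anionic oxygenation. Dimethyldioxirane in acetone–CH2Cl2 at 0 °C should epoxidise the C2=C3 bond to racemic cis-2,3-epoxy-5,7,8-trimethoxy-2-[5-methoxy-2,4-di(propan-2-yloxy)phenyl]chroman-4-one F7. Catalytic p-TsOH in CH2Cl2 should open the epoxide at C2 and, after proton loss from C3, give flavonol 21.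

**Further compounds**

F1 | step 10 | 3-[5-methoxy-2,4-di(propan-2-yloxy)phenyl]prop-2-yn-1-ol | COc1cc(C#CCO)c(OC(C)C)cc1OC(C)C
F2 | step 10 | 3-[5-methoxy-2,4-di(propan-2-yloxy)phenyl]prop-2-ynal | COc1cc(C#CC=O)c(OC(C)C)cc1OC(C)C
F3 | step 10 | (2Z)-3-[5-methoxy-2,4-di(propan-2-yloxy)phenyl]-3-(2,3,5-trimethoxyphenoxy)prop-2-enal | O=C/C=C(\Oc1cc(OC)cc(OC)c1OC)c1cc(OC)c(OC(C)C)cc1OC(C)C
F4 | step 12 | 1-(2-hydroxy-3,4,6-trimethoxyphenyl)ethan-1-one | CC(=O)c1c(OC)cc(OC)c(OC)c1O
F5 | step 12 | 5-methoxy-2,4-di(propan-2-yloxy)benzaldehyde | COc1cc(C=O)c(OC(C)C)cc1OC(C)C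
F6 | step 12 | (2E)-1-(2-hydroxy-3,4,6-trimethoxyphenyl)-3-[5-methoxy-2,4-di(propan-2-yloxy)phenyl]prop-2-en-1-one | COc1cc(OC)c(C(=O)/C=C/c2cc(OC)c(OC(C)C)cc2OC(C)C)c(O)c1OC
F7 | step 13 | racemic cis-2,3-epoxy-5,7,8-trimethoxy-2-[5-methoxy-2,4-di(propan-2-yloxy)phenyl]chroman-4-one (one enantiomer drawn) | O=C1c2c(OC)cc(OC)c(OC)c2O[C@]2(c3cc(OC)c(OC(C)C)cc3OC(C)C)O[C@H]12
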